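## Retrosynthetic overview
1. The depside is cut at its central aryl ester C(acyl)–O bond. This bond is made last, with every OH free, from the A-ring acid (5-chloro-2,4-dihydroxy-3,6-dimethylbenzoic acid) and the 4-OH of the B-ring phenol (methyl 2,4-dihydroxy-3,5,6-trimethylbenzoate).
2. The A-ring acid comes from chlorination of commercial 2,4-dihydroxy-3,6-dimethylbenzoic acid at C5, its only free ring position.
3. The B-ring phenol comes from commercial methyl 2,4-dihydroxy-3,6-dimethylbenzoate (synthetic oakmoss odorant) by C5 formylation, then deoxygenation of CHO to CH3.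
4. No ring is formed, since both benzene rings are bought intact. Bond order: B-ring C–C, A-ring C–Cl, then the C–O union.

Assumption: the target has no stereocentre and no configurationally stable axis. It is achiral, so the given SMILES is the full description and there is no enantiomer to select.
Numbering used in all names: C1 carries the carboxyl carbon and C2 the chelated OH.

## Route

Step 1
Reactants: 1 methyl 2,4-dihydroxy-3,6-dimethylbenzoate
Product: 3 methyl 5-formyl-2,4-dihydroxy-3,6-dimethylbenzoate, via chloro ether 2 (not isolated)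
Conditions: Cl2CHOMe (1.5 equiv), TiCl4 (3 equiv), CH2Cl2, −10 °C → rt; then 1 M HCl, 0 °C
Reagents that add atoms: dichloromethyl methyl ether, COC(Cl)Cl; water, O
Why: Rieche formylation works here because C5 is the only free ring carbon, is ortho to 4-OH and para to 2-OH, and the titanium phenoxide delivers the electrophile ortho, with aqueous acid then hydrolysing 2 to the aldehyde.

Step 2
Reactants: 3 methyl 5-formyl-2,4-dihydroxy-3,6-dimethylbenzoate
Product: 5 methyl 2,4-dihydroxy-3,5,6-trimethylbenzoate, via benzylic alcohol 4 (not isolated)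
Conditions: Et3SiH (3 equiv), TFA–CH2Cl2 (1:2), 0 °C → rt
Reagents that add atoms: none
Why: Ionic hydrogenation takes the aldehyde to CH3 because the o,p-dihydroxy-stabilised benzylic cation forms twice and is trapped by silane each time, the fully substituted ring rules out diarylmethane formation, and the ester and phenols are inert.

Step 3
Reactants: 6 2,4-dihydroxy-3,6-dimethylbenzoic acid
Product: 7 5-chloro-2,4-dihydroxy-3,6-dimethylbenzoic acid
Conditions: SO2Cl2 (1.05 equiv), Et2O, 0 °C → rt
Reagents that add atoms: sulfuryl chloride, O=S(=O)(Cl)Cl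
Why: Electrophilic aromatic chlorination goes to the single free C–H (ortho to 4-OH, para to 2-OH), and the cold, non-basic medium keeps CO2H protonated so ipso attack and chlorodecarboxylation stay slow, as in the classical 5-halogenation of β-resorcylic acid.

Step 4
Reactants: 7 5-chloro-2,4-dihydroxy-3,6-dimethylbenzoic acid; 5 methyl 2,4-dihydroxy-3,5,6-trimethylbenzoate
Product: 10 methyl 4-[(5-chloro-2,4-dihydroxy-3,6-dimethylbenzoyl)oxy]-2-hydroxy-3,5,6-trimethylbenzoate, via enol ester 8 (not isolated), via quinoketene 9 (not isolated)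
Conditions: (i) N-ethynyl-N-methyl-p-toluenesulfonamide (MYTsA, 1.0 equiv), DCE, 0 °C → rt, 2 h; (ii) slow addition (3 h) to 5 (1.5 equiv), CSA (10 mol %), 4 Å MS, DCE, 40 °C
Reagents that add atoms: N-ethynyl-N-methyl-p-toluenesulfonamide (MYTsA), C#CN(C)S(=O)(=O)c1ccc(C)cc1 (its atoms are carried in 8 only)
Why: Proposed new method: acid-gated ynamide depside coupling, in which only the CO2H of 7 (pKa about 3) can protonate the sulfonyl ynamide, so the carboxylate adds through oxygen, remote from the crowded carbonyl, and gives 8 with all phenols untouched; catalytic CSA then C-protonates the enamide and turns the leaving group into a neutral amide, so the di-ortho-substituted, o,p-dihydroxy-stabilised aroyl unit ionises unimolecularly (A_AC1, as for mesitoates) to the acylium ion and its conjugate base 9, whose linear sp carbon is open to the hindered 4-OH of 5 while the proton returns to the cycle; the 2-OH of 5 is locked in its ester chelate, the 4-OH of the acyl half is deactivated by the ortho Cl and the para acyl group, neither ring has a C–H for Friedel–Crafts or Fries chemistry, and slow addition into excess 5 suppresses oligodepsides; the closest known reaction types are ynamide-mediated amide, ester and macrolactone formation through α-acyloxyenamides, acid-catalysed acyl transfer from ethoxyvinyl esters, and the TFAA or carbodiimide depside condensation, none shown for an unprotected tetra-ortho-substituted depside junction.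

## Compound list
1 | methyl 2,4-dihydroxy-3,6-dimethylbenzoate | COC(=O)c1c(C)cc(O)c(C)c1O | starting material
2 | rac-methyl 5-[chloro(methoxy)methyl]-2,4-dihydroxy-3,6-dimethylbenzoate (transient, titanium-bound) | COC(Cl)c1c(C)c(C(=O)OC)c(O)c(C)c1O | intermediate
3 | methyl 5-formyl-2,4-dihydroxy-3,6-dimethylbenzoate | COC(=O)c1c(C)c(C=O)c(O)c(C)c1O | intermediate
4 | methyl 2,4-dihydroxy-5-(hydroxymethyl)-3,6-dimethylbenzoate | COC(=O)c1c(C)c(CO)c(O)c(C)c1O | intermediate
5 | methyl 2,4-dihydroxy-3,5,6-trimethylbenzoate | COC(=O)c1c(C)c(C)c(O)c(C)c1O | intermediate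
6 | 2,4-dihydroxy-3,6-dimethylbenzoic acid | OC(=O)c1c(C)cc(O)c(C)c1O | starting material
7 | 5-chloro-2,4-dihydroxy-3,6-dimethylbenzoic acid | OC(=O)c1c(C)c(Cl)c(O)c(C)c1O | intermediate
8 | 1-[methyl(4-methylbenzenesulfonyl)amino]ethenyl 5-chloro-2,4-dihydroxy-3,6-dimethylbenzoate | C=C(OC(=O)c1c(C)c(Cl)c(O)c(C)c1O)N(C)S(=O)(=O)c1ccc(C)cc1 | intermediate
9 | 4-chloro-3-hydroxy-2,5-dimethyl-6-(oxomethylidene)cyclohexa-2,4-dien-1-one | O=C=C1C(=O)C(C)=C(O)C(Cl)=C1C | intermediate
10 | methyl 4-[(5-chloro-2,4-dihydroxy-3,6-dimethylbenzoyl)oxy]-2-hydroxy-3,5,6-trimethylbenzoate (achiral) | COC(=O)c1c(C)c(C)c(OC(=O)c2c(C)c(Cl)c(O)c(C)c2O)c(C)c1O | target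

## Summary
Total step count: 4. Longest linear sequence: 3 (steps 1, 2, 4).

Steps most likely to fail:

**Step 4 (the proposed new coupling).**
- Risks:
  - The acyl half may acylate itself and give oligodepsides.
  - Phenol 5 may attack the imidate carbon of protonated 8 instead of the acyl carbon, which would acetylate 5.
  - The 2-OH may cyclise onto the protonated enamide.
- Fallback (known chemistry; protecting group plus late chlorination): it sets out from 1, uses 5 as the phenol partner, and comes back at 10.
  - Compound 1 is benzylated at the non-chelated 4-OH (BnBr, K2CO3, acetone, reflux) to methyl 4-(benzyloxy)-2-hydroxy-3,6-dimethylbenzoate F1.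
  - Saponification (KOH, aq. DMSO, 90 °C, then cold HCl) gives 4-(benzyloxy)-2-hydroxy-3,6-dimethylbenzoic acid F2.
  - The classical condensation with 5 (TFAA, toluene, rt) gives methyl 4-{[4-(benzyloxy)-2-hydroxy-3,6-dimethylbenzoyl]oxy}-2-hydroxy-3,5,6-trimethylbenzoate F3.
  - Hydrogenolysis (H2, 10% Pd/C, EtOAc) gives methyl 4-[(2,4-dihydroxy-3,6-dimethylbenzoyl)oxy]-2-hydroxy-3,5,6-trimethylbenzoate F4.
  - Chlorination with SO2Cl2 (1.0 equiv, Et2O–CH2Cl2, 0 °C) at the only aromatic C–H of F4 gives 10. Placing chlorine after the hydrogenolysis avoids hydrodechlorination.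

**Step 3 (chlorination of the free acid).**
- Risk: ipso attack at C1 with chlorodecarboxylation, or decarboxylation of 7 on handling.
- Fallback (chlorinate at the ester stage, then unmask the acid): it sets out from 1 and comes back at 7. Compound 1 is chlorinated (SO2Cl2, Et2O, 0 °C) to methyl 5-chloro-2,4-dihydroxy-3,6-dimethylbenzoate F5. The hindered ester of F5 is then cleaved by the A_AC1 route (conc. H2SO4, 0 °C → rt, poured onto ice) to give 7.

**Step 1 (formylation).**
- Risk: the ester-bearing, titanium-chelated ring may react sluggishly or incompletely.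
- Fallback (aminomethylation and hydrogenolysis instead of formylation and deoxygenation): it sets out from 1, comes back at 5, and so replaces step 2 as well. A Mannich reaction (aq. Me2NH, aq. HCHO, EtOH, rt → 50 °C) gives methyl 5-[(dimethylamino)methyl]-2,4-dihydroxy-3,6-dimethylbenzoate F6. Hydrogenolysis of F6 (H2 5 bar, Pd/C, MeOH–AcOH, 60 °C) gives 5.

## Further compounds
F1 | step 4 | methyl 4-(benzyloxy)-2-hydroxy-3,6-dimethylbenzoate | COC(=O)c1c(C)cc(OCc2ccccc2)c(C)c1O
F2 | step 4 | 4-(benzyloxy)-2-hydroxy-3,6-dimethylbenzoic acid | OC(=O)c1c(C)cc(OCc2ccccc2)c(C)c1O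
F3 | step 4 | methyl 4-{[4-(benzyloxy)-2-hydroxy-3,6-dimethylbenzoyl]oxy}-2-hydroxy-3,5,6-trimethylbenzoate | COC(=O)c1c(C)c(C)c(OC(=O)c2c(C)cc(OCc3ccccc3)c(C)c2O)c(C)c1O
F4 | step 4 | methyl 4-[(2,4-dihydroxy-3,6-dimethylbenzoyl)oxy]-2-hydroxy-3,5,6-trimethylbenzoate | COC(=O)c1c(C)c(C)c(OC(=O)c2c(C)cc(O)c(C)c2O)c(C)c1O
F5 | step 3 | methyl 5-chloro-2,4-dihydroxy-3,6-dimethylbenzoate | COC(=O)c1c(C)c(Cl)c(O)c(C)c1O
F6 | step 1 | methyl 5-[(dimethylamino)methyl]-2,4-dihydroxy-3,6-dimethylbenzoate | COC(=O)c1c(C)c(CN(C)C)c(O)c(C)c1O
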